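**The pitfall.** A curve that bends over near half of the charge looks like an equilibrium, yet a flask whose charge has simply passed through bends the same way. You asked for a quick number on this flask and your hunch is that more time helps; here is our reckoning.

| flask | E | temperature | remark | time |
|---|---|---|---|---|
| midnight | 0.20 M | 100 °C | the very flask that is asked about, followed so far |  |
| dawn | 0.30 M | 95 °C | run made earlier |  |
| flask | 0.20 M | 100 °C |  | 8.0 d |

| run | time / h | L / % |
|---|---|---|
| midnight | 6.00 | 0.8 |
| midnight | 20.0 | 6.5 |
| midnight | 30.0 | 15.3 |
| midnight | 50.0 | 26.8 |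
| midnight | 72.0 | 35.1 |
| midnight | 96.0 | 43.9 |
| midnight | 120 | 48.5 |
| dawn | 1.50 | 0.2 |
| dawn | 2.50 | 1.5 |
| dawn | 4.00 | 0.4 |
| dawn | 6.00 | 0.4 |
| dawn | 10.0 | 1.4 |
| dawn | 15.0 | 2.9 |
| dawn | 20.0 | 5.0 |

(standard deviation of a reading: 1 percentage point)

- given per volume of solution although it is solid: E
- removed L is counted in
- what was read earlier has a scatter of 1 percentage point, one standard deviation
- at the start none of E is in solution

- eta: at 8.0 d raise the temperature by 15 K, then wait 15 d
- beta: change nothing and wait 15 d more
- alpha: at 8.0 d take out 90 % of the L then present, then wait 15 d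

1. L, in percent of the E first charged, at 8.0 d
2. the remedy with the largest gain of L, or "none" below 2 percentage points (eta / beta / alpha / none)
3. L present, with what was taken out counted in, in percent of the E first charged, after eta
4. L present, with what was taken out counted in, in percent of the E first charged, after alpha

**Solid feed.** E starts as a solid, so we read L in molarity. At 20.0 h the dawn run held 0.0150 M of L and the midnight run 0.0130 M. Within the scatter, the dawn charge, larger than the midnight one, shows no larger output, though its cooler bath is mixed in.

**Clearing time.** So we take the rise of L from 20.0 h to 30.0 h in the midnight run, 0.00176 M h⁻¹, as a feed that holds while solid lasts. Charge divided by feed gives 114 h; we call this the clearing time. For this flask it is shorter than the wait of 192 h, and the last reading already lies past it. The last rise was about half the one before. If the rises keep shrinking so, they add as much again, and we commit to 53.1 % and to no useful remedy. That assumes the unread rest of the charge does not return to L.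

**The check.** The forecast gives 59 %, 68 % after eta, 85 % after alpha and alpha as best, on “a reversible E⇌L equilibrium, tentatively”. The flask gives 49.8 %, then 50.1 % after eta and 50.5 % after alpha. The gains are 0.38 percentage points, 0.23 points and 0.77 points for eta, beta and alpha, all under 2 points, so the best is none.

    Z → L (k = 0.0211 h⁻¹, Ea = 114 kJ mol⁻¹)
    2 Z ⇌ G (K = 0.610 M⁻¹, k = 0.137 M⁻¹ h⁻¹, Ea = 107 kJ mol⁻¹, ΔH = −32.0 kJ mol⁻¹)
    Z + L → Q (k = 0.123 M⁻¹ h⁻¹, Ea = 81.0 kJ mol⁻¹)
    E ⇌ Z, rate k4*(cs4 - [Z]) while solid is left; crystals form when [Z] > cs4 (solubility = 0.120 M, k = 0.0522 h⁻¹)
    (constants at 100 °C)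

**What ran.** In this flask E went into solution while solid stood, half that turnover done by 25.7 h, and solid E was down to 0 % at 96.0 h, inside the clearing time of 114 h. Meanwhile Z passed into L, half done by 57.1 h, and Z + L into Q, half done by 73.7 h, until at 192 h Z stood at 0.867 % beside L at 49.8 % and Q at 49.4 %. The neighbour flask with 0.80 M of E has, at the same feed, a clearing time of 455 h, longer than its 192 h, and then still held 37.1 % as solid E.

The numbers in the tables were generated by integration with made-up constants.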